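The two bonds that fuse pyranone ring C to ring A, O1–C8a and C4–C4a, are cut together. These two ortho carbons of ring A, with the C5 oxygen next to C4a, are the retron of an unsymmetrical aryne that takes up an O-nucleophile at C8a and an acyl group at C4a. In the key step the alkoxide of (S)-3-hydroxy-N-methoxy-N-methyl-3-phenylpropanamide adds to 3,5-bis(benzyloxy)benzyne and the aryl anion closes onto the amide carbonyl, giving the (2S)-flavanone in one operation. The C3 oxygen is then installed trans by Rubottom oxidation, esterified with (S)-2-methylbutanoic acid, and the benzyl ethers are removed.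

Key step: step 4

Remark on the chemistry: the C3 oxygen is left out of the key-step precursor on purpose, because an acyl or silyl group on a neighbouring oxygen would migrate to the alkoxide that the key step needs; it is introduced afterwards under substrate control. Compounds 1, 3 and 15 are taken to be commercially available.

Step 1
Reactants: 1 ethyl (3S)-3-hydroxy-3-phenylpropanoate
Product: 2 (3S)-3-hydroxy-N-methoxy-N-methyl-3-phenylpropanamide
Conditions: MeNH(OMe)·HCl, iPrMgCl, THF, −20 → 0 °C
Reagents that add atoms: N,O-dimethylhydroxylamine hydrochloride CNOC.Cl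
Why: aminolysis of the ester by the chloromagnesium amide of N,O-dimethylhydroxylamine should tolerate the free alcohol as its magnesium alkoxide and leave the carbinol stereocenter untouched.

Step 2
Reactants: 3 3,5-bis(benzyloxy)phenol
Product: 4 3,5-bis(benzyloxy)-2-bromophenol
Conditions: NBS (1.0 equiv), CH2Cl2, −78 °C → rt
Reagents that add atoms: N-bromosuccinimide O=C1CCC(=O)N1Br
Why: electrophilic aromatic bromination of the phenol at low temperature should favour a position ortho to the hydroxyl group over the more hindered C4 between the two benzyloxy groups.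

Step 3
Reactants: 4 3,5-bis(benzyloxy)-2-bromophenol
Product: 7 3,5-bis(benzyloxy)-2-(trimethylsilyl)phenyl trifluoromethanesulfonate, via aryl silyl ether 5 (not isolated), via lithium phenolate 6 (not isolated)
Conditions: HMDS, THF, 70 °C, then concentrate; n-BuLi, THF, −100 → −78 °C; Tf2O, −100 °C → rt
Reagents that add atoms: hexamethyldisilazane C[Si](C)(C)N[Si](C)(C)C; trifluoromethanesulfonic anhydride O=S(=O)(OS(=O)(=O)C(F)(F)F)C(F)(F)F
Why: O-silylation, bromine–lithium exchange and 1,3 O-to-C silyl shift (retro-Brook rearrangement) should give the ortho-silyl phenolate, which is trapped as its triflate in the usual one-flask route from ortho-bromophenols to ortho-silylaryl triflates.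

Step 4
Reactants: 2 (3S)-3-hydroxy-N-methoxy-N-methyl-3-phenylpropanamide; 7 3,5-bis(benzyloxy)-2-(trimethylsilyl)phenyl trifluoromethanesulfonate
Product: 11 (2S)-5,7-bis(benzyloxy)-2-phenylchroman-4-one, via potassium alkoxide 8 (not isolated), via aryne 9 (not isolated), via tetrahedral adduct 10 (not isolated)
Conditions: KH (1.0 equiv), THF, 0 °C; then KF, 18-crown-6, slow addition of 7 (1.2 equiv), THF, −20 → 0 °C; then 1 M HCl, 0 °C
Reagents that add atoms: none
Why: Proposed new method: alkoxide 8 has no exchangeable proton and should add to aryne 9 at the carbon remote from the 3-benzyloxy group (the later C8a), and the aryl anion thus formed at the later C4a, flanked by two oxygens, should attack the tethered N-methoxy-N-methylamide carbonyl to give tetrahedral adduct 10, which persists as in the Weinreb ketone synthesis and gives ketone 11 only on acidic work-up. The closest known reaction type is the annulation of arynes with ortho-hydroxyaryl esters to xanthones (O-arylation, then intramolecular acylation of the aryl anion), supported by the known insertions of arynes into alcohol O–H bonds and into amide N–C(O) bonds, whereas an aliphatic 3-hydroxy amide as the partner has not been shown. Ring C is closed by 6-exo-trig attack of the aryl carbanion on the amide carbonyl, so the operation is a formal [4+2] annulation that makes O1–C8a first and C4–C4a second. No stereocenter is created, because C2 is carried over from 2 with its C–O bond intact and the hemiaminal carbon of 10 is lost on work-up. The step needs regioselective addition to the unsymmetrical aryne, which the inductive effect of the benzyloxy group next to the triple bond should secure (aryne distortion), and acylation of the aryl anion in preference to its protonation, which the pre-formed alkoxide, the aprotic medium and the six-membered transition state should secure. Holding the carbonyl as 10 until work-up keeps the base-sensitive flavanone from enolisation and retro-oxa-Michael opening, which would racemise C2.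

Step 5
Reactants: 11 (2S)-5,7-bis(benzyloxy)-2-phenylchroman-4-one
Product: 12 (2S)-5,7-bis(benzyloxy)-2-phenyl-4-(trimethylsilyloxy)-2H-chromene
Conditions: TMSOTf, Et3N, CH2Cl2, 0 °C; non-aqueous work-up
Reagents that add atoms: trimethylsilyl trifluoromethanesulfonate C[Si](C)(C)OS(=O)(=O)C(F)(F)F
Why: soft enolisation of the aryl ketone gives the silyl enol ether without a free enolate, so that opening of ring C to the chalcone and loss of the C2 configuration should be avoided.

Step 6
Reactants: 12 (2S)-5,7-bis(benzyloxy)-2-phenyl-4-(trimethylsilyloxy)-2H-chromene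
Product: 14 (2R,3R)-5,7-bis(benzyloxy)-3-hydroxy-2-phenylchroman-4-one, via silyloxy epoxide 13 (not isolated)
Conditions: DMDO (in acetone), CH2Cl2, −40 → 0 °C; then 1 M HCl, THF, 0 °C
Reagents that add atoms: dimethyldioxirane CC1(C)OO1
Why: in this Rubottom oxidation dimethyldioxirane should epoxidise the enol ether on the face opposite to the 2-phenyl group and acid should open the silyloxy epoxide to the alpha-hydroxy ketone, so that C3 is set trans to C2 by substrate control, which is also the thermodynamically preferred diequatorial arrangement.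

Step 7
Reactants: 14 (2R,3R)-5,7-bis(benzyloxy)-3-hydroxy-2-phenylchroman-4-one; 15 (2S)-2-methylbutanoic acid
Product: 16 (2R,3R)-5,7-bis(benzyloxy)-4-oxo-2-phenylchroman-3-yl (2S)-2-methylbutanoate
Conditions: DCC, DMAP (cat.), CH2Cl2, 0 °C → rt
Reagents that add atoms: none
Why: Steglich esterification of the secondary alcohol under nearly neutral conditions should leave the enolisable C3 center, ring C and the alpha stereocenter of the acid unchanged.

Step 8
Reactants: 16 (2R,3R)-5,7-bis(benzyloxy)-4-oxo-2-phenylchroman-3-yl (2S)-2-methylbutanoate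
Product: 17 (2R,3R)-5,7-dihydroxy-4-oxo-2-phenylchroman-3-yl (2S)-2-methylbutanoate
Conditions: H2 (1 atm), Pd/C (10%), EtOAc, rt
Reagents that add atoms: none
Why: hydrogenolysis of the two aryl benzyl ethers should be much faster than cleavage of the cyclic benzylic C2–O1 bond or reduction of the ketone and should leave the ester and all three stereocenters unchanged.

Compound list
1 | ethyl (3S)-3-hydroxy-3-phenylpropanoate | CCOC(=O)C[C@H](O)c1ccccc1 | starting material
2 | (3S)-3-hydroxy-N-methoxy-N-methyl-3-phenylpropanamide | CON(C)C(=O)C[C@H](O)c1ccccc1 | intermediate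
3 | 3,5-bis(benzyloxy)phenol | Oc1cc(OCc2ccccc2)cc(OCc2ccccc2)c1 | starting material
4 | 3,5-bis(benzyloxy)-2-bromophenol | Oc1cc(OCc2ccccc2)cc(OCc2ccccc2)c1Br | intermediate
5 | [3,5-bis(benzyloxy)-2-bromophenoxy]trimethylsilane (not isolated) | C[Si](C)(C)Oc1cc(OCc2ccccc2)cc(OCc2ccccc2)c1Br | intermediate
6 | lithium 3,5-bis(benzyloxy)-2-(trimethylsilyl)phenolate (not isolated) | [Li+].[O-]c1cc(OCc2ccccc2)cc(OCc2ccccc2)c1[Si](C)(C)C | intermediate
7 | 3,5-bis(benzyloxy)-2-(trimethylsilyl)phenyl trifluoromethanesulfonate | C[Si](C)(C)c1c(OS(=O)(=O)C(F)(F)F)cc(OCc2ccccc2)cc1OCc1ccccc1 | intermediate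
8 | potassium (1S)-3-[methoxy(methyl)amino]-3-oxo-1-phenylpropan-1-olate (not isolated) | [K+].[O-][C@@H](CC(=O)N(C)OC)c1ccccc1 | intermediate
9 | 3,5-bis(benzyloxy)benzyne, triple bond between the former triflate and silyl carbons (not isolated) | C1#CC(OCc2ccccc2)=CC(OCc2ccccc2)=C1 | intermediate
10 | potassium (2S)-5,7-bis(benzyloxy)-4-[methoxy(methyl)amino]-2-phenylchroman-4-olate, either configuration at C4 (not isolated) | C1C([O-])(N(C)OC)c2c(OCc3ccccc3)cc(OCc3ccccc3)cc2O[C@@H]1c1ccccc1.[K+] | intermediate
11 | (2S)-5,7-bis(benzyloxy)-2-phenylchroman-4-one | C1C(=O)c2c(OCc3ccccc3)cc(OCc3ccccc3)cc2O[C@@H]1c1ccccc1 | intermediate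
12 | (2S)-5,7-bis(benzyloxy)-2-phenyl-4-(trimethylsilyloxy)-2H-chromene | C1=C(O[Si](C)(C)C)c2c(OCc3ccccc3)cc(OCc3ccccc3)cc2O[C@@H]1c1ccccc1 | intermediate
13 | 5,7-bis(benzyloxy)-3,4-epoxy-2-phenyl-4-(trimethylsilyloxy)chromane, epoxide oxygen on the face opposite to the 2-phenyl group, C2 as in 12 (not isolated) | C[Si](C)(C)O[C@@]12O[C@@H]1[C@@H](c1ccccc1)Oc1cc(OCc3ccccc3)cc(OCc3ccccc3)c12 | intermediate
14 | (2R,3R)-5,7-bis(benzyloxy)-3-hydroxy-2-phenylchroman-4-one | O[C@H]1C(=O)c2c(OCc3ccccc3)cc(OCc3ccccc3)cc2O[C@@H]1c1ccccc1 | intermediate
15 | (2S)-2-methylbutanoic acid | CC[C@H](C)C(=O)O | starting material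
16 | (2R,3R)-5,7-bis(benzyloxy)-4-oxo-2-phenylchroman-3-yl (2S)-2-methylbutanoate | CC[C@H](C)C(=O)O[C@H]1C(=O)c2c(OCc3ccccc3)cc(OCc3ccccc3)cc2O[C@@H]1c1ccccc1 | intermediate
17 | (2R,3R)-5,7-dihydroxy-4-oxo-2-phenylchroman-3-yl (2S)-2-methylbutanoate | CC[C@H](C)C(=O)O[C@H]1C(=O)c2c(O)cc(O)cc2O[C@@H]1c1ccccc1 | target

Total step count: 8. Longest linear sequence: 7 steps (steps 2 to 8, from 3).

Steps most likely to fail

Step 4 (key step, proposed new method). The aryl anion may be protonated before it closes ring C, or 8 may attack the triflyl sulfur of 7 instead of the aryne, so that only uncyclised material forms. The fallback uses known reactions, makes the two bonds one after the other and closes the ring from the arene side. Ester 1 would be O-arylated with aryne 9 (from 7, KF, 18-crown-6, THF, −20 °C; aryne insertion into an alcohol O–H bond, with retention at the carbinol carbon) to give ethyl (3S)-3-[3,5-bis(benzyloxy)phenoxy]-3-phenylpropanoate F1. Saponification (LiOH, THF/H2O, 0 °C) would give (3S)-3-[3,5-bis(benzyloxy)phenoxy]-3-phenylpropanoic acid F2. Intramolecular Friedel–Crafts acylation (trifluoroacetic anhydride, CH2Cl2, 0 °C) at one of the two equivalent positions ortho to the ether oxygen would then close ring C. The fallback sets out from 1 and 7 and comes back to the route at 11.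

Step 6. The oxidation may be unselective: attack on the face syn to the phenyl group, oxidation of the electron-rich ring A, or opening of ring C during the acidic hydrolysis of the epoxide. In the fallback the acyloxy group would be transferred to C3 in one step by alpha-acyloxylation of the ketone with an O-acyl-N-methylhydroxylamine (condensation, then [3,3]-sigmatropic shift, under mildly acidic conditions that let C3 settle trans). Acid 15 would be coupled with tert-butyl N-hydroxy-N-methylcarbamate (DCC, DMAP, CH2Cl2) to give tert-butyl N-methyl-N-{[(2S)-2-methylbutanoyl]oxy}carbamate F3. Removal of the carbamate (HCl, dioxane) would give N-methyl-O-[(2S)-2-methylbutanoyl]hydroxylamine hydrochloride F4, and 11 would be treated with F4 (DMSO, rt to 50 °C). The fallback sets out from 11 and 15 and comes back at 16, so that steps 5 to 7 are bypassed.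

Step 2. Bromination may take place at C4 between the two benzyloxy groups or a second time. The fallback replaces electrophilic substitution by directed ortho-metalation. Phenol 3 would be converted with isopropyl isocyanate (Et3N cat., CH2Cl2) into 3,5-bis(benzyloxy)phenyl N-isopropylcarbamate F5. N-Silylation in the flask and ortho-lithiation between the carbamate and the neighbouring benzyloxy group (TBSOTf, TMEDA, Et2O; n-BuLi, −78 °C; TMSCl) would give 3,5-bis(benzyloxy)-2-(trimethylsilyl)phenyl N-isopropylcarbamate F6. Cleavage of the carbamate (Et2NH, DBU, MeCN, 40 °C) would free 3,5-bis(benzyloxy)-2-(trimethylsilyl)phenol F7, which would be triflated in the same flask (PhNTf2). The fallback sets out from 3 and comes back at 7, so that steps 2 and 3 are bypassed.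

Further compounds
F1 | step 4 | ethyl (3S)-3-[3,5-bis(benzyloxy)phenoxy]-3-phenylpropanoate | CCOC(=O)C[C@H](Oc1cc(OCc2ccccc2)cc(OCc2ccccc2)c1)c1ccccc1
F2 | step 4 | (3S)-3-[3,5-bis(benzyloxy)phenoxy]-3-phenylpropanoic acid | OC(=O)C[C@H](Oc1cc(OCc2ccccc2)cc(OCc2ccccc2)c1)c1ccccc1
F3 | step 6 | tert-butyl N-methyl-N-{[(2S)-2-methylbutanoyl]oxy}carbamate | CC[C@H](C)C(=O)ON(C)C(=O)OC(C)(C)C
F4 | step 6 | N-methyl-O-[(2S)-2-methylbutanoyl]hydroxylamine hydrochloride | CC[C@H](C)C(=O)ONC.Cl
F5 | step 2 | 3,5-bis(benzyloxy)phenyl N-isopropylcarbamate | CC(C)NC(=O)Oc1cc(OCc2ccccc2)cc(OCc2ccccc2)c1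
F6 | step 2 | 3,5-bis(benzyloxy)-2-(trimethylsilyl)phenyl N-isopropylcarbamate | CC(C)NC(=O)Oc1cc(OCc2ccccc2)cc(OCc2ccccc2)c1[Si](C)(C)C
F7 | step 2 | 3,5-bis(benzyloxy)-2-(trimethylsilyl)phenol | Oc1cc(OCc2ccccc2)cc(OCc2ccccc2)c1[Si](C)(C)C
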